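By 5.00 h, its last reading, the south-east run holds 19.7% of its charge as target, and two chemists dispute what that means for a flask charged twice as heavily.

the same everywhere: gas phase 2.7 mM (held)
- south-east: solid substrate 0.025 M; run made earlier
- flask: solid substrate 0.050 M; time 50 h

south-east run (percent of the solid substrate charged): time / h: target / % = 0.417: 1.5; 0.667: 1.6; 1.00: 2.2; 1.33: 3.7; 2.00: 7.7; 3.00: 10.4; 5.00: 19.7

(each reading ± 0.5 percentage points)

- solid, in amounts per volume of the solution: solid substrate
- at the start none of the solid substrate is in solution
- at the start none of the gas phase is in solution

1. when, up to 50 h, the flask holds most target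
2. the amount of target, in percent of the solid substrate charged, at that time

Both write the balance of the solid substrate, the limiting reagent: what leaves the charge is take-up per hour times hours. From 2.00 h to 5.00 h the readings climb 0.0400 h⁻¹ of the charge. The first chemist holds take-up constant in amount per hour, so the flask's larger charge sees a smaller fraction, 0.0200 h⁻¹. Her charge life, the hours a charge lasts at that take-up, is 50.0 h, which means 100% target at the limit. The second chemist keeps 0.0400 h⁻¹ as the fraction of whatever solid remains, and gets 86.5% at 50 h.

At 5.00 h, the last south-east reading, the two curves part by 1.9 percentage points, against a scatter of 0.5 points, and one reading is thin ground. I side with the first, and take 50.0 h as a longest life: the slope counts target, and any solid substrate leaving by another road shortens it.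

The forecast takes neither figure exactly: 93% (from 75% to 100%) at 50 h, on the ground that “the amount should simply rise until the time limit”.

The flask peaks at 30.7 h with 32.3%. On rate the flask sides with the first chemist: at 5.00 h it holds 9.40% target, half of the south-east run's 18.8% without scatter. The second view keeps the short span of the south-east readings, where the two curves lay close.

    dissolved gas + target → over-reaction product (k = 0.0100 M⁻¹ s⁻¹)
    starting material → side product (k = 3.50 × 10⁻⁴ s⁻¹)
    solid substrate ⇌ starting material, rate k3*(cs3 - [starting material]) while solid is left; crystals form when [starting material] > cs3 (solubility = 13.0 mM, k = 3.60 × 10⁻⁵ s⁻¹)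
    starting material + dissolved gas → target (k = 0.470 M⁻¹ s⁻¹)
    gas phase ⇌ dissolved gas, rate k5*(csat - [dissolved gas]) (kL = 4.50 × 10⁻⁴ s⁻¹)

Read from the solid's own fall, 16.4% by 5.00 h, the flask's charge life is 30.6 h, shorter than 50.0 h, and at the best time solid substrate stands at 0%. Dissolved gas turning target into over-reaction product holds the peak down: without that step the flask reaches 72.3%, not 32.3%. The neighbour charged with 0.013 M has a target-slope life of 13.0 h; it peaks at 54.2% and holds 1.13% target at 50.0 h.

The runs come from a simulation with made-up constants, noise included.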